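Retrosynthesis: invert the C4–O bond (trans from cis), then strip the hydrogens at C2, C3 and C4 back to the flat isoflavone. Ring C is then cut at C2–C3 and O1–C8a together, leaving an open 2-fluorodeoxybenzoin and a two-atom C=O unit (ethyl formate); the last cut is C3–C1' (ketone α-arylation).
Enabling feature: C4, raised to the ketone level, lies between C3 and C4a of ring A. It acidifies the C3 methylene (also benzylic to ring B) and makes C8a, the ortho carbon of ring A carrying fluorine as a helper, a vinylogous acyl fluoride, so a C=O unit can bind C3 through carbon and C8a through oxygen.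
The unit enters at the formate level rather than as formaldehyde. A β-hydroxy ketone would lose water before its oxygen could attack the electron-rich ring A, whereas the formyl enolate cannot; step 7 removes the extra C2=C3 unsaturation at no cost in steps.
Forward: rings A and B come from benzenoid starting materials (steps 1–2 and 3–4) and are joined at C3–C1' (step 5). Ring C, the only ring that is built, closes in step 6.
Stereochemistry: one asymmetric transfer hydrogenation cascade with dynamic kinetic resolution sets C3 and C4 (cis-3S,4S) under catalyst control, a Mitsunobu inversion at C4 gives the trans-(3S,4R) series, and the benzyl groups leave last.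

Key step: step 6

Remark on the chemistry: the SMILES descriptors read as (3S,4R), so ring B at C3 and OH at C4 are trans on ring C. Isoflavan numbering is used (O1, C2, C3, C4, C4a, C5 to C8, C8a; ring B C1' to C6'), and 2,3-dimethoxy-1,4-benzoquinone is taken as commercially available.

Step 1
Reactants: 1 1,2,3-trimethoxybenzene
Product: 3 1-fluoro-2,3,4-trimethoxybenzene, via 2,3,4-trimethoxyphenyllithium 2 (not isolated)
Conditions: n-BuLi, TMEDA, THF, 0 °C to rt; NFSI, THF, −78 °C to rt; H2O work-up
Reagents that add atoms: N-fluorobenzenesulfonimide (NFSI), O=S(=O)(c1ccccc1)N(F)S(=O)(=O)c1ccccc1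
Why: Directed ortho-metalation followed by electrophilic fluorination: the only protons next to a methoxy group are the equivalent C4–H and C6–H, so a single aryllithium forms and takes F from the N–F reagent.

Step 2
Reactants: 3 1-fluoro-2,3,4-trimethoxybenzene; 4 N-methoxy-N-methylacetamide
Product: 6 1-(2-fluoro-3,4,5-trimethoxyphenyl)ethan-1-one, via (2-fluoro-3,4,5-trimethoxyphenyl)lithium 5 (not isolated)
Conditions: n-BuLi, THF, −78 °C; 4, −78 °C to 0 °C; H2O work-up
Reagents that add atoms: N-methoxy-N-methylacetamide (4), CC(=O)N(C)OC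
Why: Directed ortho-metalation and Weinreb ketone synthesis: fluorine acidifies its ortho proton more than methoxy does (the same preference is known for 3-fluoroveratrole), 5 does not lose LiF at −78 °C, and the chelated tetrahedral adduct prevents a second addition.

Step 3
Reactants: 7 2,3-dimethoxy-1,4-benzoquinone
Product: 9 1,4-bis(benzyloxy)-2,3-dimethoxybenzene, via 2,3-dimethoxyhydroquinone 8 (not isolated)
Conditions: Na2S2O4, THF/H2O, rt, N2; crude 8, BnBr, K2CO3, DMF, 60 °C
Reagents that add atoms: benzyl bromide, BrCc1ccccc1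
Why: Dithionite reduction of the quinone and double Williamson ether synthesis, which need no regiocontrol because 8 is symmetric, give benzyl ethers that withstand every base, hydride and coupling step up to step 10.

Step 4
Reactants: 9 1,4-bis(benzyloxy)-2,3-dimethoxybenzene
Product: 10 2,5-bis(benzyloxy)-1-bromo-3,4-dimethoxybenzene
Conditions: NBS (1 equiv), MeCN, 0 °C to rt, dark
Reagents that add atoms: N-bromosuccinimide, O=C1CCC(=O)N1Br
Why: Electrophilic aromatic bromination: the two free positions of the tetraalkoxybenzene ring are equivalent and far more electron-rich than the benzyl phenyl rings, and the first bromine slows a second substitution.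

Step 5
Reactants: 6 1-(2-fluoro-3,4,5-trimethoxyphenyl)ethan-1-one; 10 2,5-bis(benzyloxy)-1-bromo-3,4-dimethoxybenzene
Product: 11 2-[2,5-bis(benzyloxy)-3,4-dimethoxyphenyl]-1-(2-fluoro-3,4,5-trimethoxyphenyl)ethan-1-one
Conditions: Pd2(dba)3 (cat.), Xantphos (cat.), K3PO4, toluene, 90 °C
Reagents that add atoms: none
Why: Palladium-catalysed α-arylation of a methyl ketone (Buchwald–Hartwig type): zerovalent palladium inserts only into C–Br, the C–F bond and the weak base K3PO4 do not interfere, and the wide-bite-angle ligand together with the ortho-benzyloxy group should stop the reaction after one arylation.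

Step 6
Reactants: 11 2-[2,5-bis(benzyloxy)-3,4-dimethoxyphenyl]-1-(2-fluoro-3,4,5-trimethoxyphenyl)ethan-1-one; 12 ethyl formate
Product: 14 3-[2,5-bis(benzyloxy)-3,4-dimethoxyphenyl]-6,7,8-trimethoxy-4H-chromen-4-one (isoflavone), via sodium formyl enolate 13 (not isolated)
Conditions: NaH (slight excess), HCO2Et (excess), THF, 0 °C to rt; volatiles distilled off, DMF, 100 to 110 °C, same flask
Reagents that add atoms: ethyl formate (12), CCOC=O
Why: NaH removes a C3 proton (acidified by C4=O and ring B) and the enolate attacks ethyl formate in a crossed Claisen condensation (C2–C3 bond), pulled forward by deprotonation to the stabilised enolate 13. On heating in DMF the enolate oxygen of 13, the former carbonyl oxygen of the formate, adds to C8a, the fluorine-bearing β-carbon of the C4(=O)–C4a=C8a unit, and the Meisenheimer adduct expels fluoride (SNAr addition–elimination, O1–C8a bond), so the intact C=O of the formate becomes O1–C2. The closest known reaction types are the Claisen formylation of deoxybenzoins in the classical isoflavone synthesis and the base-mediated, metal-free cyclisation of 1-(2-haloaryl)-1,3-dicarbonyl compounds to chromones. Ring C closes as a six-membered ring in the 6-endo-trig mode with respect to C4a=C8a. No stereocentre is formed, and the flat, achiral product is what step 7 needs. The step needs C- over O-formylation (secured by reversibility, since only the C-formyl compound is drained as its enolate), the Z-enolate (which equilibrates freely) and a single site of substitution (C8a bears the only leaving group conjugated with the carbonyl group); the retarding methoxy donors of ring A are offset by fluoride as the best SNAr nucleofuge, by intramolecularity and by precipitation of NaF.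

Step 7
Reactants: 14 3-[2,5-bis(benzyloxy)-3,4-dimethoxyphenyl]-6,7,8-trimethoxy-4H-chromen-4-one
Product: 16 (3S,4S)-3-[2,5-bis(benzyloxy)-3,4-dimethoxyphenyl]-6,7,8-trimethoxychroman-4-ol (3,4-cis), via racemic isoflavanone 15 (not isolated)
Conditions: RuCl[(S,S)-TsDPEN](p-cymene) (cat.), HCO2H/Et3N (5:2), EtOAc, 40 °C
Reagents that add atoms: none
Why: Noyori-type asymmetric transfer hydrogenation cascade: the ruthenium hydride first adds 1,4 to the chromenone (known for isoflavones and other 3-substituted chromones) to give 15, whose C3 epimerises fast through the enol, and the (S,S)-catalyst then reduces only the (3S)-ketone, delivering hydride to the face of C4=O anti to ring B in the usual aryl ketone sense (4S), a dynamic kinetic resolution that sets both centres as cis-(3S,4S).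

Step 8
Reactants: 16 (3S,4S)-3-[2,5-bis(benzyloxy)-3,4-dimethoxyphenyl]-6,7,8-trimethoxychroman-4-ol
Product: 17 (3S,4R)-3-[2,5-bis(benzyloxy)-3,4-dimethoxyphenyl]-6,7,8-trimethoxychroman-4-yl 4-nitrobenzoate (3,4-trans)
Conditions: 4-O2NC6H4CO2H, PPh3, DIAD, toluene, −10 °C to rt
Reagents that add atoms: 4-nitrobenzoic acid, O=C(O)c1ccc([N+](=O)[O-])cc1
Why: Mitsunobu reaction: the carboxylate displaces the oxyphosphonium group from the face anti to ring B with inversion at C4 (4S to 4R), any ion-pair leakage at this electron-rich benzylic carbon should be captured from the same open face, so both paths lead to the trans ester, and C3 is not touched.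

Step 9
Reactants: 17 (3S,4R)-3-[2,5-bis(benzyloxy)-3,4-dimethoxyphenyl]-6,7,8-trimethoxychroman-4-yl 4-nitrobenzoate
Product: 18 (3S,4R)-3-[2,5-bis(benzyloxy)-3,4-dimethoxyphenyl]-6,7,8-trimethoxychroman-4-ol (3,4-trans)
Conditions: K2CO3 (cat.), MeOH/THF, 0 °C to rt
Reagents that add atoms: none
Why: Base-catalysed transesterification with acyl–oxygen cleavage, so the C4–O bond and both stereocentres stay as they are.

Step 10
Reactants: 18 (3S,4R)-3-[2,5-bis(benzyloxy)-3,4-dimethoxyphenyl]-6,7,8-trimethoxychroman-4-ol
Product: 19 (3S,4R)-3-(2,5-dihydroxy-3,4-dimethoxyphenyl)-6,7,8-trimethoxychroman-4-ol (target)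
Conditions: H2 (1 atm), Pd/C, EtOAc, rt; filtration and evaporation under argon
Reagents that add atoms: none
Why: Catalytic hydrogenolysis of the two aryl benzyl ethers, which under neutral conditions is much faster than cleavage of the secondary C4–OH; no acid is present that could ionise C4 and close the 2'-OH onto it, and exclusion of air keeps the hydroquinone from oxidising.

Compound list
1 | 1,2,3-trimethoxybenzene | COc1cccc(OC)c1OC | starting material
2 | 2,3,4-trimethoxyphenyllithium | [Li]c1ccc(OC)c(OC)c1OC | intermediate
3 | 1-fluoro-2,3,4-trimethoxybenzene | COc1ccc(F)c(OC)c1OC | intermediate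
4 | N-methoxy-N-methylacetamide | CC(=O)N(C)OC | starting material
5 | (2-fluoro-3,4,5-trimethoxyphenyl)lithium | [Li]c1cc(OC)c(OC)c(OC)c1F | intermediate
6 | 1-(2-fluoro-3,4,5-trimethoxyphenyl)ethan-1-one | CC(=O)c1cc(OC)c(OC)c(OC)c1F | intermediate
7 | 2,3-dimethoxy-1,4-benzoquinone | COC1=C(OC)C(=O)C=CC1=O | starting material
8 | 2,3-dimethoxybenzene-1,4-diol | COc1c(O)ccc(O)c1OC | intermediate
9 | 1,4-bis(benzyloxy)-2,3-dimethoxybenzene | COc1c(OCc2ccccc2)ccc(OCc2ccccc2)c1OC | intermediate
10 | 2,5-bis(benzyloxy)-1-bromo-3,4-dimethoxybenzene | COc1c(OCc2ccccc2)cc(Br)c(OCc2ccccc2)c1OC | intermediate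
11 | 2-[2,5-bis(benzyloxy)-3,4-dimethoxyphenyl]-1-(2-fluoro-3,4,5-trimethoxyphenyl)ethan-1-one | COc1cc(C(=O)Cc2cc(OCc3ccccc3)c(OC)c(OC)c2OCc2ccccc2)c(F)c(OC)c1OC | intermediate
12 | ethyl formate | CCOC=O | starting material
13 | sodium (Z)-2-[2,5-bis(benzyloxy)-3,4-dimethoxyphenyl]-3-(2-fluoro-3,4,5-trimethoxyphenyl)-3-oxoprop-1-en-1-olate | [Na+].[O-]/C=C(\C(=O)c1cc(OC)c(OC)c(OC)c1F)c1cc(OCc2ccccc2)c(OC)c(OC)c1OCc1ccccc1 | intermediate
14 | 3-[2,5-bis(benzyloxy)-3,4-dimethoxyphenyl]-6,7,8-trimethoxy-4H-chromen-4-one | COc1cc2c(c(OC)c1OC)OC=C(c1cc(OCc3ccccc3)c(OC)c(OC)c1OCc1ccccc1)C2=O | intermediate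
15 | racemic 3-[2,5-bis(benzyloxy)-3,4-dimethoxyphenyl]-6,7,8-trimethoxychroman-4-one | COc1cc2c(c(OC)c1OC)OCC(c1cc(OCc3ccccc3)c(OC)c(OC)c1OCc1ccccc1)C2=O | intermediate
16 | (3S,4S)-3-[2,5-bis(benzyloxy)-3,4-dimethoxyphenyl]-6,7,8-trimethoxychroman-4-ol (cis) | COc1cc2c(c(OC)c1OC)OC[C@H](c1cc(OCc3ccccc3)c(OC)c(OC)c1OCc1ccccc1)[C@@H]2O | intermediate
17 | (3S,4R)-3-[2,5-bis(benzyloxy)-3,4-dimethoxyphenyl]-6,7,8-trimethoxychroman-4-yl 4-nitrobenzoate (trans) | COc1cc2c(c(OC)c1OC)OC[C@H](c1cc(OCc3ccccc3)c(OC)c(OC)c1OCc1ccccc1)[C@H]2OC(=O)c1ccc([N+](=O)[O-])cc1 | intermediate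
18 | (3S,4R)-3-[2,5-bis(benzyloxy)-3,4-dimethoxyphenyl]-6,7,8-trimethoxychroman-4-ol (trans) | COc1cc2c(c(OC)c1OC)OC[C@H](c1cc(OCc3ccccc3)c(OC)c(OC)c1OCc1ccccc1)[C@H]2O | intermediate
19 | (3S,4R)-3-(2,5-dihydroxy-3,4-dimethoxyphenyl)-6,7,8-trimethoxychroman-4-ol | COc1cc2c(c(OC)c1OC)OC[C@H](c1cc(O)c(OC)c(OC)c1O)[C@H]2O | target

Total step count: 10. Longest linear sequence: 8 steps (1, 2, 5 to 10, or 3, 4, 5 to 10).

Steps most likely to fail

Step 6: addition of the stabilised enolate oxygen to ring A, which carries three methoxy donors, may be so slow that retro-Claisen loss of the formyl group and thermal decomposition take over. The fallback builds ring C on ring A first and makes the C3–C1' bond last. It sets out from 1 and 10 and comes back to the route at 14.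
- Aryllithium 2, made from 1 as in step 1, is quenched with B(OMe)3 and oxidised with H2O2 to 2,3,4-trimethoxyphenol F1.
- BF3·OEt2 in AcOH (acylation with Fries-type migration to the free ortho position) gives 1-(2-hydroxy-3,4,5-trimethoxyphenyl)ethan-1-one F2.
- N,N-dimethylformamide dimethyl acetal converts it into (E)-3-(dimethylamino)-1-(2-hydroxy-3,4,5-trimethoxyphenyl)prop-2-en-1-one F3.
- Iodine in CHCl3 closes and iodinates this to 3-iodo-6,7,8-trimethoxy-4H-chromen-4-one F4.
- Bromide 10 is turned by n-BuLi, B(OiPr)3 and aqueous acid into [2,5-bis(benzyloxy)-3,4-dimethoxyphenyl]boronic acid F5.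
- Suzuki–Miyaura coupling of F4 and F5 (Pd(PPh3)4, Na2CO3, DME/H2O) gives 14.

Step 8: loss of the C3 proton from the activated alcohol (elimination towards the conjugated alkene, which erases C3) may outrun substitution at C4. The fallback makes the elimination deliberate and resets both centres by reagent-controlled syn addition. It sets out from 16 and comes back at 18.
- Catalytic TsOH in toluene dehydrates 16 to 3-[2,5-bis(benzyloxy)-3,4-dimethoxyphenyl]-6,7,8-trimethoxy-2H-chromene F6.
- Monoisopinocampheylborane derived from (+)-α-pinene adds H to C3 and boron to the less substituted C4 from one face. By analogy with 1-arylcycloalkenes this should be the face leading to the (3S,4R) series, giving the 3,4-trans (isoflavan-4-yl)(isopinocampheyl)borane F7.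
- NaOH/H2O2 oxidises the C–B bond with retention to 18. The trans relation follows from the syn addition.

Step 7: hydride transfer to C2 of the electron-rich vinylogous ester may stall, or the two reductions may interfere, so that conversion or facial discrimination is poor. The fallback separates the two events. It sets out from 14 and comes back at 16. LiBH(s-Bu)3 in THF at −78 °C performs the conjugate reduction, and protonation gives racemic 15, which is isolated. The transfer hydrogenation with RuCl[(S,S)-TsDPEN](p-cymene) and HCO2H/Et3N is then run on the isoflavanone alone, the substrate class on which this dynamic kinetic resolution is best established. New compounds on this way: none F0.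

Further compounds
F1 | step 6 | 2,3,4-trimethoxyphenol | COc1ccc(O)c(OC)c1OC
F2 | step 6 | 1-(2-hydroxy-3,4,5-trimethoxyphenyl)ethan-1-one | CC(=O)c1cc(OC)c(OC)c(OC)c1O
F3 | step 6 | (E)-3-(dimethylamino)-1-(2-hydroxy-3,4,5-trimethoxyphenyl)prop-2-en-1-one | CN(C)/C=C/C(=O)c1cc(OC)c(OC)c(OC)c1O
F4 | step 6 | 3-iodo-6,7,8-trimethoxy-4H-chromen-4-one | COc1cc2c(c(OC)c1OC)OC=C(I)C2=O
F5 | step 6 | [2,5-bis(benzyloxy)-3,4-dimethoxyphenyl]boronic acid | COc1c(OCc2ccccc2)cc(B(O)O)c(OCc2ccccc2)c1OC
F6 | step 8 | 3-[2,5-bis(benzyloxy)-3,4-dimethoxyphenyl]-6,7,8-trimethoxy-2H-chromene | COc1cc2c(c(OC)c1OC)OCC(c1cc(OCc3ccccc3)c(OC)c(OC)c1OCc1ccccc1)=C2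
F7 | step 8 | 3,4-trans (isoflavan-4-yl)(isopinocampheyl)borane | C[C@H]1[C@H](B[C@H]4c5cc(OC)c(OC)c(OC)c5OC[C@@H]4c6cc(OCc7ccccc7)c(OC)c(OC)c6OCc6ccccc6)C[C@@H]2C[C@H]1C2(C)C
F0 | step 7 | none | none
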